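**Retrosynthetic overview** (butenolide numbering used throughout: O1, C2 = lactone C=O, C3 = C–CH3, C4 = C–CO2H, C5 = stereocentre, R)

1. Target 14 ⇐ tert-butyl ester 13 (acid cleavage) ⇐ hydroxy α-methylene lactone 11 (O-acetylation and shift of C3=CH2 into the ring as C3=C4).
2. Key disconnection C4–C5: 11 ⇐ the acyclic, achiral aldehyde/allylic bromide 8, by a chromium-catalysed asymmetric intramolecular allylation.
3. Enabling feature: the primary oxygen at the end of the C13 side chain (the acetate O) can serve as the alkoxy group of an ester at C2. C5 (as aldehyde) and C4 (as γ-carbon of a 2-(bromomethyl)butenedioate) then sit in one chain, and the C4–C5 bond closes an 18-membered ring (C2, C3, C4, C5, thirteen CH2, O).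
4. The γ-hydroxy ester so formed contracts across the ring to the five-membered lactone O1–C2–C3–C4–C5 and releases the chain oxygen for the acetate; 8 ⇐ itaconic anhydride 1 + tert-butanol 2 + tetradecane-1,14-diol 4.
5. Ring order: temporary 18-membered lactone first, then the five-membered lactone by ring contraction, both in step 5; no other ring is made.

Key step: step 5

Assumption: both geometric isomers of the allylic bromide (7, 8) give the same allylchromium, so the drawn (Z) geometry is not critical; the C4 epimers of 9–12 are carried as a mixture because step 6 removes this stereocentre.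

**Step 1**
Reactants: 1 itaconic anhydride; 2 tert-butanol
Product: 3 4-tert-butyl hydrogen itaconate (4-tert-butoxy-2-methylidene-4-oxobutanoic acid)
Conditions: t-BuOH (excess), toluene, 85 °C
Reagents that add atoms: none
Why: Regioselective alcoholysis of the cyclic anhydride (acyl substitution) should occur at the non-conjugated, more electrophilic carbonyl, leaving the conjugated acid free.

**Step 2**
Reactants: 3 4-tert-butyl hydrogen itaconate; 4 tetradecane-1,14-diol (fourfold excess, recovered)
Product: 5 1-(14-hydroxytetradecyl) 4-tert-butyl 2-methylidenebutanedioate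
Conditions: DCC, DMAP (cat.), CH2Cl2/THF, 0 °C to rt
Reagents that add atoms: none
Why: Steglich esterification of the conjugated acid; the excess of the symmetric diol should hold the reaction at the monoester.

**Step 3**
Reactants: 5 1-(14-hydroxytetradecyl) 4-tert-butyl 2-methylidenebutanedioate
Product: 7 1-(14-hydroxytetradecyl) 4-tert-butyl (2Z)-2-(bromomethyl)but-2-enedioate, via vicinal dibromide 6 (not isolated)
Conditions: Br2, CH2Cl2, rt, dark; then Et3N (1.1 equiv), 0 °C
Reagents that add atoms: bromine, BrBr
Why: Electrophilic bromine addition to the 1,1-disubstituted alkene followed by E2 loss of HBr across C3–C4 (H α to the tert-butyl ester, tertiary bromide) should give the allylic bromide, as is standard for itaconate diesters.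

**Step 4**
Reactants: 7 1-(14-hydroxytetradecyl) 4-tert-butyl (2Z)-2-(bromomethyl)but-2-enedioate
Product: 8 1-(14-oxotetradecyl) 4-tert-butyl (2Z)-2-(bromomethyl)but-2-enedioate
Conditions: Dess–Martin periodinane, CH2Cl2, rt
Reagents that add atoms: none
Why: Dess–Martin oxidation of the primary alcohol is neutral and should leave the allylic bromide and the tert-butyl ester untouched.

**Step 5**
Reactants: 8 1-(14-oxotetradecyl) 4-tert-butyl (2Z)-2-(bromomethyl)but-2-enedioate
Product: 11 tert-butyl (5R)-5-(13-hydroxytridecyl)-3-methylidene-2-oxooxolane-4-carboxylate, via macrocyclic silyl ether 9 (not isolated), via macrocyclic hydroxy lactone 10 (not isolated)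
Conditions: CrCl2 (15 mol%), ligand L (18 mol%; one antipode of 1,8-bis(4-isopropyl-4,5-dihydrooxazol-2-yl)-3,6-diphenyl-9H-carbazole, chosen for Si-face attack), Mn powder, Me3SiCl, i-Pr2NEt (cat.), THF, rt, 8 added by syringe pump (final 2 mM); then 1 M HCl/THF; then TsOH·H2O (5 mol%), CH2Cl2, rt
Reagents that add atoms: none
Why: CrCl2 inserts into the allylic C–Br bond to give an allylchromium of trivalent chromium carrying the chiral tridentate ligand, which adds through its γ-carbon (C4) to the tethered aldehyde carbon (C5) in a chair-like six-membered transition state, closing the 18-membered ring (exo attack on the C=O, with allyl transposition that leaves C3=CH2), while Me3SiCl silylates the chromium alkoxide and Mn returns chromium to the divalent state. The closest known reaction type is the chromium-catalysed asymmetric Nozaki–Hiyama–Kishi 2-(alkoxycarbonyl)allylation of aliphatic aldehydes to α-methylene-γ-butyrolactones, together with intramolecular Nozaki–Hiyama–Kishi macrocyclisations. After desilylation the C5 hydroxyl attacks the macrocyclic ester carbonyl C2 across the ring (5-exo-trig acyl substitution), so the 18-membered lactone contracts to the five-membered lactone O1–C2–C3–C4–C5 and the tether leaves as the free primary alcohol at the chain end. C5 is set by the ligand on chromium (attack on the Si face of the aldehyde gives R); C4 is set relative to C5 by the chair transition state and is erased in step 6. The step needs ring closure over oligomerisation (slow addition at high dilution), γ- over α-attack of the allyl unit (cyclic transition state) and attack on the aldehyde but not on the esters (carbonyl selectivity and low basicity of organochromium reagents).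

**Step 6**
Reactants: 11 tert-butyl (5R)-5-(13-hydroxytridecyl)-3-methylidene-2-oxooxolane-4-carboxylate
Product: 13 tert-butyl (5R)-5-(13-acetoxytridecyl)-3-methyl-2-oxo-2,5-dihydrofuran-4-carboxylate, via exo-methylene acetate 12 (not isolated)
Conditions: Ac2O, Et3N, DMAP (cat.), CH2Cl2, 0 °C to rt
Reagents that add atoms: acetic anhydride, CC(=O)OC(C)=O
Why: DMAP-catalysed acetylation of the primary alcohol, then an Et3N-mediated 1,3-prototropic shift through deprotonation at C4 (α to the ester, vinylogously α to the lactone) should give the conjugated tetrasubstituted butenolide, removing the C4 stereocentre and leaving C5 untouched.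

**Step 7**
Reactants: 13 tert-butyl (5R)-5-(13-acetoxytridecyl)-3-methyl-2-oxo-2,5-dihydrofuran-4-carboxylate
Product: 14 (5R)-5-(13-acetoxytridecyl)-3-methyl-2-oxo-2,5-dihydrofuran-4-carboxylic acid
Conditions: CF3CO2H/CH2Cl2 (1:3), rt
Reagents that add atoms: none
Why: Acidolysis of the tert-butyl ester (loss of isobutene) should free the acid; the primary acetate, the lactone and the C5 centre are stable to these conditions.

**Compound list**

1 | itaconic anhydride (3-methylideneoxolane-2,5-dione) | C=C1CC(=O)OC1=O | starting material
2 | tert-butanol | CC(C)(C)O | starting material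
3 | 4-tert-butyl hydrogen itaconate | C=C(CC(=O)OC(C)(C)C)C(=O)O | intermediate
4 | tetradecane-1,14-diol | OCCCCCCCCCCCCCCO | starting material
5 | 1-(14-hydroxytetradecyl) 4-tert-butyl 2-methylidenebutanedioate | C=C(CC(=O)OC(C)(C)C)C(=O)OCCCCCCCCCCCCCCO | intermediate
6 | 1-(14-hydroxytetradecyl) 4-tert-butyl 2-bromo-2-(bromomethyl)butanedioate (racemic) | BrCC(Br)(CC(=O)OC(C)(C)C)C(=O)OCCCCCCCCCCCCCCO | intermediate
7 | 1-(14-hydroxytetradecyl) 4-tert-butyl (2Z)-2-(bromomethyl)but-2-enedioate | OCCCCCCCCCCCCCCOC(=O)/C(CBr)=C/C(=O)OC(C)(C)C | intermediate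
8 | 1-(14-oxotetradecyl) 4-tert-butyl (2Z)-2-(bromomethyl)but-2-enedioate | O=CCCCCCCCCCCCCCOC(=O)/C(CBr)=C/C(=O)OC(C)(C)C | intermediate
9 | tert-butyl (5R)-3-methylidene-2-oxo-5-(trimethylsilyloxy)-1-oxacyclooctadecane-4-carboxylate (macrocycle numbering, C4 epimers) | C=C1C(=O)OCCCCCCCCCCCCC[C@@H](O[Si](C)(C)C)C1C(=O)OC(C)(C)C | intermediate
10 | tert-butyl (5R)-5-hydroxy-3-methylidene-2-oxo-1-oxacyclooctadecane-4-carboxylate (macrocycle numbering, C4 epimers) | C=C1C(=O)OCCCCCCCCCCCCC[C@@H](O)C1C(=O)OC(C)(C)C | intermediate
11 | tert-butyl (5R)-5-(13-hydroxytridecyl)-3-methylidene-2-oxooxolane-4-carboxylate (C4 epimers) | OCCCCCCCCCCCCC[C@H]1OC(=O)C(=C)C1C(=O)OC(C)(C)C | intermediate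
12 | tert-butyl (5R)-5-(13-acetoxytridecyl)-3-methylidene-2-oxooxolane-4-carboxylate (C4 epimers) | CC(=O)OCCCCCCCCCCCCC[C@H]1OC(=O)C(=C)C1C(=O)OC(C)(C)C | intermediate
13 | tert-butyl (5R)-5-(13-acetoxytridecyl)-3-methyl-2-oxo-2,5-dihydrofuran-4-carboxylate | CC(=O)OCCCCCCCCCCCCC[C@H]1OC(=O)C(C)=C1C(=O)OC(C)(C)C | intermediate
14 | (5R)-5-(13-acetoxytridecyl)-3-methyl-2-oxo-2,5-dihydrofuran-4-carboxylic acid | CC(=O)OCCCCCCCCCCCCC[C@H]1OC(=O)C(C)=C1C(=O)O | target

**Step count and risks**

Total step count: 7. Longest linear sequence: 7 (1 → 3 → 5 → 7 → 8 → 11 → 13 → 14; 2 and 4 enter in steps 1 and 2).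

Steps most likely to fail:

Step 5. Chain growth between two molecules may outrun the 18-membered ring closure, and facial discrimination by the chromium ligand may erode when the addition has to pass through a macrocyclic transition state. The fallback gives up the tether and runs the same bond formation between two molecules; it sets out from 7 (with 4 for the aldehyde partner) and comes back at 12. Compound 7 is acetylated (Ac2O, Sc(OTf)3 cat., MeCN, 0 °C) to 1-(14-acetoxytetradecyl) 4-tert-butyl (2Z)-2-(bromomethyl)but-2-enedioate F1. Diol 4 is monoacetylated (Ac2O, pyridine, diol in excess) to 14-hydroxytetradecyl acetate F2, which is oxidised (Dess–Martin periodinane) to 14-oxotetradecyl acetate F3. F1 and F3 are coupled at normal concentration under the CrCl2/ligand L/Mn/Me3SiCl system, a known intermolecular asymmetric 2-(alkoxycarbonyl)allylation, to the open-chain silyl ether adduct F4. Aqueous acid gives the open-chain hydroxy diester F5, which on TsOH treatment should lactonise to 12 with loss of F2 (returned to the oxidation). Compound 12 is then isomerised with Et3N to 13 as in step 6.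

Step 6. Configuration at C5 may be partly lost by γ-deprotonation of the butenolide ester (achiral 2-oxidofuran) while the amine base is still present after the double-bond shift. The fallback separates the operations and isomerises the free acid instead of the ester; it sets out from 11 and comes back at 14. Compound 11 is only acetylated (Ac2O, pyridine, 0 °C, short contact) and 12 is isolated. CF3CO2H/CH2Cl2 then gives (5R)-5-(13-acetoxytridecyl)-3-methylidene-2-oxooxolane-4-carboxylic acid F6. F6 is isomerised as its carboxylate salt (Et3N, 1 equiv, CH2Cl2, rt), where the negative charge next to C5 should disfavour a second deprotonation, to give 14 directly.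

Step 1. Acyl transfer to the hindered tertiary alcohol may be slow, so that thermal isomerisation of the anhydride to citraconic anhydride and loss of regiocontrol compete. The fallback builds the half ester by olefination instead of anhydride opening; it sets out from 2 and comes back at 3. Compound 2 is acylated with bromoacetyl bromide (N,N-dimethylaniline, Et2O, 0 °C) to tert-butyl bromoacetate F7. Triethyl phosphonoacetate is alkylated with F7 (NaH, THF) to 4-tert-butyl 1-ethyl 2-(diethoxyphosphoryl)butanedioate F8. Horner–Wadsworth–Emmons methylenation (aqueous formaldehyde, K2CO3) gives 4-tert-butyl 1-ethyl 2-methylidenebutanedioate F9. Selective saponification of the unhindered ethyl ester (LiOH, 1 equiv, THF/H2O, 0 °C) should give 3.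

**Further compounds**

F1 | step 5 | 1-(14-acetoxytetradecyl) 4-tert-butyl (2Z)-2-(bromomethyl)but-2-enedioate | CC(=O)OCCCCCCCCCCCCCCOC(=O)/C(CBr)=C/C(=O)OC(C)(C)C
F2 | step 5 | 14-hydroxytetradecyl acetate | CC(=O)OCCCCCCCCCCCCCCO
F3 | step 5 | 14-oxotetradecyl acetate | CC(=O)OCCCCCCCCCCCCCC=O
F4 | step 5 | open-chain silyl ether adduct, 1-(14-acetoxytetradecyl) 4-tert-butyl 3-[(1R)-14-acetoxy-1-(trimethylsilyloxy)tetradecyl]-2-methylidenebutanedioate | CC(=O)OCCCCCCCCCCCCC[C@@H](O[Si](C)(C)C)C(C(=O)OC(C)(C)C)C(=C)C(=O)OCCCCCCCCCCCCCCOC(C)=O
F5 | step 5 | open-chain hydroxy diester, 1-(14-acetoxytetradecyl) 4-tert-butyl 3-[(1R)-14-acetoxy-1-hydroxytetradecyl]-2-methylidenebutanedioate | CC(=O)OCCCCCCCCCCCCC[C@@H](O)C(C(=O)OC(C)(C)C)C(=C)C(=O)OCCCCCCCCCCCCCCOC(C)=O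
F6 | step 6 | (5R)-5-(13-acetoxytridecyl)-3-methylidene-2-oxooxolane-4-carboxylic acid | CC(=O)OCCCCCCCCCCCCC[C@H]1OC(=O)C(=C)C1C(=O)O
F7 | step 1 | tert-butyl bromoacetate | BrCC(=O)OC(C)(C)C
F8 | step 1 | 4-tert-butyl 1-ethyl 2-(diethoxyphosphoryl)butanedioate | CCOC(=O)C(CC(=O)OC(C)(C)C)P(=O)(OCC)OCC
F9 | step 1 | 4-tert-butyl 1-ethyl 2-methylidenebutanedioate | C=C(CC(=O)OC(C)(C)C)C(=O)OCC
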